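**Plan**

1. Numbering as in zeylenone: C1 = carbinol carbon carrying CH2OBz (C7), C2 = ring ketone, C3=C4 = alkene, C5 = CH–OBz, C6 = CH–OH. The feature used is the α-ketol C1(OH)–C2(=O) inside the six-membered carbocycle, which is a benzoin retron.
2. Retrosynthesis: take out C3=C4 (saturated tether, re-made by Saegusa oxidation); cut C1–C2 to an open-chain 6-keto aldehyde whose aldehyde is masked as a terminal alkene; cut C5–C6 (aldol) to protected dihydroxyacetone and pent-4-enal.
3. Forward: an aldolase-type syn aldol joins the C3 and C5 units; both benzoates are installed; ozonolysis frees the aldehyde; a carbene-catalysed benzoin closes the only ring; dehydrogenation and desilylation finish.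
4. Stereochemistry: C5 and C6 come from the amino-acid catalyst of the aldol; C1 is set in the ring closure under control of C5/C6 (chair transition state).
5. Helpers: TBS on O6 (and first on O7), terminal alkene as latent aldehyde, saturated C3–C4 during the carbene step, TMS on O1 during dehydrogenation; all are removed or converted later.

Key step: step 6

Remark: 1,3-dihydroxyacetone is sold as its crystalline hemiketal dimer, which reverts to the monomer in solution; it is written as the monomer.

**Route**

Step 1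
Reactants: 1 1,3-dihydroxyacetone
Product: 2 1,3-bis[(tert-butyldimethylsilyl)oxy]propan-2-one
Conditions: TBSCl (2.2 equiv), imidazole (4 equiv), DMF, 0 °C to rt
Reagents that add atoms: tert-butyldimethylsilyl chloride (TBSCl), CC(C)(C)[Si](C)(C)Cl
Why: Imidazole-mediated silylation of both primary hydroxyls gives the symmetrical ketone that is the established donor for amine-catalysed syn aldol reactions of dihydroxyacetone; no stereocentre is formed.

Step 2
Reactants: 2 1,3-bis[(tert-butyldimethylsilyl)oxy]propan-2-one; 3 pent-4-enal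
Product: 4 (3S,4R)-1,3-bis[(tert-butyldimethylsilyl)oxy]-4-hydroxyoct-7-en-2-one
Conditions: O-tert-butyl-D-threonine (20 mol %), 5-methyl-1H-tetrazole (10 mol %), NMP with 3 vol % water, 4 °C to rt; 2 in twofold excess, 3 added slowly
Reagents that add atoms: none
Why: Primary-amino-acid (enamine) catalysed direct syn aldol reaction of protected dihydroxyacetone, the organocatalytic counterpart of a fructose-type aldolase, in which the (Z)-enamine held by an N–H···O hydrogen bond to the silyloxy group adds through an acid-directed chair-like transition state to one aldehyde face and so sets C6 (3S) and C5 (4R) syn in one step; the D-amino acid is chosen because L-amino acids attack the aldehyde face used by L-proline and would give the (3R,4S) series.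

Step 3
Reactants: 4 (3S,4R)-1,3-bis[(tert-butyldimethylsilyl)oxy]-4-hydroxyoct-7-en-2-one
Product: 5 (3S,4R)-3-[(tert-butyldimethylsilyl)oxy]-1,4-dihydroxyoct-7-en-2-one
Conditions: HF·pyridine, pyridine, THF, 0 °C
Reagents that add atoms: none
Why: Selective desilylation, since buffered HF·pyridine cleaves the unhindered primary TBS ether much faster than the secondary TBS ether flanked by the ketone and C5, so only O7 is freed and no stereocentre is touched.

Step 4
Reactants: 5 (3S,4R)-3-[(tert-butyldimethylsilyl)oxy]-1,4-dihydroxyoct-7-en-2-one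
Product: 6 (3S,4R)-3-[(tert-butyldimethylsilyl)oxy]-2-oxooct-7-ene-1,4-diyl dibenzoate
Conditions: BzCl (2.5 equiv), pyridine, 4-(dimethylamino)pyridine (cat.), CH2Cl2, 0 °C
Reagents that add atoms: benzoyl chloride, O=C(Cl)c1ccccc1
Why: Acylation of the primary and the secondary hydroxyl installs both benzoates of the target at once, and the cold, weakly basic conditions should avoid silyl migration and β-elimination; the stereocentres are untouched.

Step 5
Reactants: 6 (3S,4R)-3-[(tert-butyldimethylsilyl)oxy]-2-oxooct-7-ene-1,4-diyl dibenzoate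
Product: 8 (3S,4R)-3-[(tert-butyldimethylsilyl)oxy]-2,7-dioxoheptane-1,4-diyl dibenzoate, via secondary ozonide 7 (not isolated)
Conditions: O3, CH2Cl2, −78 °C; then PPh3, −78 °C to rt
Reagents that add atoms: ozone, [O-][O+]=O
Why: Ozonolysis with reductive work-up turns the terminal alkene, carried as a latent aldehyde, into the C2 aldehyde with loss of one carbon as formaldehyde, while benzoates, ketone and silyl ether are inert at −78 °C.

Step 6
Reactants: 8 (3S,4R)-3-[(tert-butyldimethylsilyl)oxy]-2,7-dioxoheptane-1,4-diyl dibenzoate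
Product: 9 [(1S,5R,6S)-5-(benzoyloxy)-6-[(tert-butyldimethylsilyl)oxy]-1-hydroxy-2-oxocyclohexyl]methyl benzoate (zeylenone numbering)
Conditions: 3-benzyl-5-(2-hydroxyethyl)-4-methylthiazolium chloride (20 mol %), Et3N (40 mol %), t-BuOH–CH2Cl2 (0.02 M), 40 °C
Reagents that add atoms: none
Why: The thiazol-2-ylidene adds to the aldehyde carbon C2 and proton transfer gives the Breslow intermediate (an acyl anion equivalent), whose carbinol carbon attacks the ketone C1 intramolecularly; proton transfer and loss of the carbene then release the α-ketol. The closest known reaction type is the carbene-catalysed intramolecular crossed aldehyde–ketone benzoin cyclisation to six-membered tertiary α-ketols, which has also been applied to carbohydrate-derived dicarbonyl compounds. The carbocycle closes in a 6-exo-trig mode. The new stereocentre C1 is set by substrate control: in the chair-like transition state the C5 benzoate, the C6 silyl ether and the CH2OBz branch of the ketone are equatorial, the C6–O bond is anti to the incoming carbon (polar Felkin–Anh) and the ketone oxygen is axial next to the enol O–H that delivers the proton, so the tertiary hydroxyl should end cis to the C6 oxygen (1S); the sulfur flank of the thiazolylidene, which bears no substituent, leaves room for the equatorial CH2OBz group. The step needs the aldehyde as donor and the ketone as acceptor, and ring closure ahead of dimerisation, enolate aldol reactions and β-elimination of the C5 benzoate: only the aldehyde can form a Breslow intermediate, the ketone is activated by its two α-oxygens, the saturated C3–C4 tether excludes homoenolate and γ-elimination pathways, and high dilution with a weak amine base in sub-stoichiometric amount keeps the bimolecular and E1cB pathways slow.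

Step 7
Reactants: 9 [(1S,5R,6S)-5-(benzoyloxy)-6-[(tert-butyldimethylsilyl)oxy]-1-hydroxy-2-oxocyclohexyl]methyl benzoate
Product: 11 [(1S,5R,6S)-5-(benzoyloxy)-6-[(tert-butyldimethylsilyl)oxy]-2-oxo-1-[(trimethylsilyl)oxy]cyclohex-3-en-1-yl]methyl benzoate, via bis(trimethylsilyl) enol ether 10 (not isolated)
Conditions: TMSOTf (3 equiv), Et3N (4 equiv), CH2Cl2, 0 °C; then Pd(OAc)2 (1.1 equiv), MeCN, rt
Reagents that add atoms: trimethylsilyl trifluoromethanesulfonate (TMSOTf), C[Si](C)(C)OS(=O)(=O)C(F)(F)F
Why: Saegusa–Ito oxidation, in which TMSOTf/Et3N silylates the tertiary hydroxyl and forms the only possible silyl enol ether (C2=C3, C1 being quaternary) and Pd(OAc)2 converts it through the palladium enolate and β-hydride elimination into the C3=C4 enone without touching a stereocentre.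

Step 8
Reactants: 11 [(1S,5R,6S)-5-(benzoyloxy)-6-[(tert-butyldimethylsilyl)oxy]-2-oxo-1-[(trimethylsilyl)oxy]cyclohex-3-en-1-yl]methyl benzoate
Product: 12 zeylenone, [(1S,5R,6S)-5-(benzoyloxy)-1,6-dihydroxy-2-oxocyclohex-3-en-1-yl]methyl benzoate
Conditions: aq. HF (48 %), MeCN, 0 °C to rt
Reagents that add atoms: none
Why: Global desilylation under acidic fluoride conditions removes the tertiary TMS ether and the hindered secondary TBS ether without base, so the benzoates should not migrate and the γ-benzoyloxy enone should not eliminate.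

**Compound list**

1 | 1,3-dihydroxyacetone | O=C(CO)CO | starting material
2 | 1,3-bis[(tert-butyldimethylsilyl)oxy]propan-2-one | CC(C)(C)[Si](C)(C)OCC(=O)CO[Si](C)(C)C(C)(C)C | intermediate
3 | pent-4-enal | C=CCCC=O | starting material
4 | (3S,4R)-1,3-bis[(tert-butyldimethylsilyl)oxy]-4-hydroxyoct-7-en-2-one | CC(C)(C)[Si](C)(C)OCC(=O)[C@@H](O[Si](C)(C)C(C)(C)C)[C@H](O)CCC=C | intermediate
5 | (3S,4R)-3-[(tert-butyldimethylsilyl)oxy]-1,4-dihydroxyoct-7-en-2-one | OCC(=O)[C@@H](O[Si](C)(C)C(C)(C)C)[C@H](O)CCC=C | intermediate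
6 | (3S,4R)-3-[(tert-butyldimethylsilyl)oxy]-2-oxooct-7-ene-1,4-diyl dibenzoate | O=C(OCC(=O)[C@@H](O[Si](C)(C)C(C)(C)C)[C@H](OC(=O)c1ccccc1)CCC=C)c1ccccc1 | intermediate
7 | secondary ozonide of 6, (3S,4R)-3-[(tert-butyldimethylsilyl)oxy]-2-oxo-6-(1,2,4-trioxolan-3-yl)hexane-1,4-diyl dibenzoate (not isolated) | O=C(OCC(=O)[C@@H](O[Si](C)(C)C(C)(C)C)[C@H](OC(=O)c1ccccc1)CCC1OCOO1)c1ccccc1 | intermediate
8 | (3S,4R)-3-[(tert-butyldimethylsilyl)oxy]-2,7-dioxoheptane-1,4-diyl dibenzoate | O=C(OCC(=O)[C@@H](O[Si](C)(C)C(C)(C)C)[C@H](OC(=O)c1ccccc1)CCC=O)c1ccccc1 | intermediate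
9 | [(1S,5R,6S)-5-(benzoyloxy)-6-[(tert-butyldimethylsilyl)oxy]-1-hydroxy-2-oxocyclohexyl]methyl benzoate | O=C(OC[C@@]1(O)C(=O)CC[C@@H](OC(=O)c2ccccc2)[C@@H]1O[Si](C)(C)C(C)(C)C)c1ccccc1 | intermediate
10 | [(1S,5R,6S)-5-(benzoyloxy)-6-[(tert-butyldimethylsilyl)oxy]-1,2-bis[(trimethylsilyl)oxy]cyclohex-2-en-1-yl]methyl benzoate (not isolated) | O=C(OC[C@@]1(O[Si](C)(C)C)C(O[Si](C)(C)C)=CC[C@@H](OC(=O)c2ccccc2)[C@@H]1O[Si](C)(C)C(C)(C)C)c1ccccc1 | intermediate
11 | [(1S,5R,6S)-5-(benzoyloxy)-6-[(tert-butyldimethylsilyl)oxy]-2-oxo-1-[(trimethylsilyl)oxy]cyclohex-3-en-1-yl]methyl benzoate | O=C(OC[C@@]1(O[Si](C)(C)C)C(=O)C=C[C@@H](OC(=O)c2ccccc2)[C@@H]1O[Si](C)(C)C(C)(C)C)c1ccccc1 | intermediate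
12 | zeylenone, [(1S,5R,6S)-5-(benzoyloxy)-1,6-dihydroxy-2-oxocyclohex-3-en-1-yl]methyl benzoate | O=C(OC[C@@]1(O)C(=O)C=C[C@@H](OC(=O)c2ccccc2)[C@@H]1O)c1ccccc1 | target

Total step count: 8. Longest linear sequence: 8 steps (1 to 12).

**Steps most likely to fail**

Step 6. Two processes may defeat the ring closure. The acyl anion equivalent may attack the other face of the ketone, through the chair with CH2OBz axial and the azolium remote from it, which would give the C1 epimer. The base may also remove the C6 proton of the α-silyloxy ketone and expel the C5 benzoate (E1cB) before the ring closes. The fallback closes the ring before either benzoate is present and acylates afterwards. It sets out from 5. TESCl and imidazole in DMF should give (3S,4R)-3-[(tert-butyldimethylsilyl)oxy]-1,4-bis[(triethylsilyl)oxy]oct-7-en-2-one F1. Ozone in CH2Cl2 at −78 °C followed by PPh3 should give, by way of the secondary ozonide of F1 F2 (not isolated), (4R,5S)-5-[(tert-butyldimethylsilyl)oxy]-6-oxo-4,7-bis[(triethylsilyl)oxy]heptanal F3. This benzoate-free keto aldehyde has no acyloxy leaving group, so the carbene-catalysed benzoin cyclisation can be run with stronger base. It can also be run with (5aS,10bR)-5a,10b-dihydro-2-(pentafluorophenyl)-4H,6H-indeno[2,1-b][1,2,4]triazolo[4,3-d][1,4]oxazinium tetrafluoroborate or its enantiomer, whichever is matched, to steer the ketone face by the catalyst. The product should be (2S,3S,4R)-3-[(tert-butyldimethylsilyl)oxy]-2-hydroxy-4-[(triethylsilyl)oxy]-2-{[(triethylsilyl)oxy]methyl}cyclohexan-1-one F4. Pyridinium p-toluenesulfonate in MeOH at 0 °C should remove both triethylsilyl ethers and leave the hindered secondary TBS ether, giving (2S,3S,4R)-3-[(tert-butyldimethylsilyl)oxy]-2,4-dihydroxy-2-(hydroxymethyl)cyclohexan-1-one F5. BzCl and pyridine at 0 °C should acylate the primary and the secondary hydroxyl but not the tertiary one, which comes back to the route at 9.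

Step 2. The unbranched, enolisable aldehyde may undergo self-condensation under amine catalysis faster than the cross-aldol, or the syn/anti and facial selectivity may be too low. The fallback replaces the catalytic enamine aldol by an auxiliary-controlled boron enolate aldol and builds the benzoyloxymethyl ketone afterwards. It sets out from 3. The auxiliary reagent (S)-4-benzyl-3-{[(tert-butyldimethylsilyl)oxy]acetyl}oxazolidin-2-one F6 is made from (S)-4-benzyloxazolidin-2-one, n-BuLi and (tert-butyldimethylsilyloxy)acetyl chloride. Its (Z)-boron enolate (Bu2BOTf, dibutylboron triflate, with Et3N in CH2Cl2 at −78 to 0 °C) should add to 3 in an Evans syn-glycolate aldol to give (S)-4-benzyl-3-[(2S,3R)-2-[(tert-butyldimethylsilyl)oxy]-3-hydroxyhept-6-enoyl]oxazolidin-2-one F7. MeNHOMe·HCl and AlMe3 should give (2S,3R)-2-[(tert-butyldimethylsilyl)oxy]-3-hydroxy-N-methoxy-N-methylhept-6-enamide F8. BzCl and pyridine should give (2S,3R)-2-[(tert-butyldimethylsilyl)oxy]-1-[methoxy(methyl)amino]-1-oxohept-6-en-3-yl benzoate F9. Chloromethyllithium (from ICH2Cl and MeLi·LiBr at −78 °C) should give (3S,4R)-3-[(tert-butyldimethylsilyl)oxy]-1-chloro-2-oxooct-7-en-4-yl benzoate F10. Displacement of chloride with benzoic acid and Cs2CO3 in DMF comes back to the route at 6.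

Step 7. Zerovalent palladium formed in the oxidation may ionise the newly allylic C5 benzoate, or the enone may be dehydrogenated further towards a phenol. The fallback replaces the palladium-mediated dehydrogenation by α-selenenylation and selenoxide syn-elimination. It sets out from 10. PhSeCl in CH2Cl2 at −78 °C should give [(1S,5R,6S)-5-(benzoyloxy)-6-[(tert-butyldimethylsilyl)oxy]-2-oxo-3-(phenylselanyl)-1-[(trimethylsilyl)oxy]cyclohexyl]methyl benzoate F11 as a mixture at C3. H2O2 and pyridine in CH2Cl2 at 0 °C should oxidise it to the selenoxide of F11 F12 (not isolated), which eliminates to the C3=C4 enone and comes back to the route at 11.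

Further compounds
F1 | step 6 | (3S,4R)-3-[(tert-butyldimethylsilyl)oxy]-1,4-bis[(triethylsilyl)oxy]oct-7-en-2-one | CC[Si](CC)(CC)OCC(=O)[C@@H](O[Si](C)(C)C(C)(C)C)[C@H](O[Si](CC)(CC)CC)CCC=C
F2 | step 6 | secondary ozonide of F1 | CC[Si](CC)(CC)OCC(=O)[C@@H](O[Si](C)(C)C(C)(C)C)[C@H](O[Si](CC)(CC)CC)CCC1OCOO1
F3 | step 6 | (4R,5S)-5-[(tert-butyldimethylsilyl)oxy]-6-oxo-4,7-bis[(triethylsilyl)oxy]heptanal | CC[Si](CC)(CC)OCC(=O)[C@@H](O[Si](C)(C)C(C)(C)C)[C@H](O[Si](CC)(CC)CC)CCC=O
F4 | step 6 | (2S,3S,4R)-3-[(tert-butyldimethylsilyl)oxy]-2-hydroxy-4-[(triethylsilyl)oxy]-2-{[(triethylsilyl)oxy]methyl}cyclohexan-1-one | CC[Si](CC)(CC)OC[C@@]1(O)C(=O)CC[C@@H](O[Si](CC)(CC)CC)[C@@H]1O[Si](C)(C)C(C)(C)C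
F5 | step 6 | (2S,3S,4R)-3-[(tert-butyldimethylsilyl)oxy]-2,4-dihydroxy-2-(hydroxymethyl)cyclohexan-1-one | OC[C@@]1(O)C(=O)CC[C@@H](O)[C@@H]1O[Si](C)(C)C(C)(C)C
F6 | step 2 | (S)-4-benzyl-3-{[(tert-butyldimethylsilyl)oxy]acetyl}oxazolidin-2-one | O=C1OC[C@H](Cc2ccccc2)N1C(=O)CO[Si](C)(C)C(C)(C)C
F7 | step 2 | (S)-4-benzyl-3-[(2S,3R)-2-[(tert-butyldimethylsilyl)oxy]-3-hydroxyhept-6-enoyl]oxazolidin-2-one | O=C1OC[C@H](Cc2ccccc2)N1C(=O)[C@@H](O[Si](C)(C)C(C)(C)C)[C@H](O)CCC=C
F8 | step 2 | (2S,3R)-2-[(tert-butyldimethylsilyl)oxy]-3-hydroxy-N-methoxy-N-methylhept-6-enamide | CON(C)C(=O)[C@@H](O[Si](C)(C)C(C)(C)C)[C@H](O)CCC=C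
F9 | step 2 | (2S,3R)-2-[(tert-butyldimethylsilyl)oxy]-1-[methoxy(methyl)amino]-1-oxohept-6-en-3-yl benzoate | CON(C)C(=O)[C@@H](O[Si](C)(C)C(C)(C)C)[C@H](OC(=O)c1ccccc1)CCC=C
F10 | step 2 | (3S,4R)-3-[(tert-butyldimethylsilyl)oxy]-1-chloro-2-oxooct-7-en-4-yl benzoate | ClCC(=O)[C@@H](O[Si](C)(C)C(C)(C)C)[C@H](OC(=O)c1ccccc1)CCC=C
F11 | step 7 | [(1S,5R,6S)-5-(benzoyloxy)-6-[(tert-butyldimethylsilyl)oxy]-2-oxo-3-(phenylselanyl)-1-[(trimethylsilyl)oxy]cyclohexyl]methyl benzoate | O=C(OC[C@@]1(O[Si](C)(C)C)C(=O)C([Se]c2ccccc2)C[C@@H](OC(=O)c2ccccc2)[C@@H]1O[Si](C)(C)C(C)(C)C)c1ccccc1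
F12 | step 7 | selenoxide of F11 | O=C(OC[C@@]1(O[Si](C)(C)C)C(=O)C([Se](=O)c2ccccc2)C[C@@H](OC(=O)c2ccccc2)[C@@H]1O[Si](C)(C)C(C)(C)C)c1ccccc1
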